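Ring C of the upper (epiafzelechin) unit is cut across two opposite bonds, O1–C8a and C2–C3. The C2=O1 carbonyl of 4-benzyloxybenzaldehyde is annulated onto a four-atom C3–C4–C4a–C8a unit, the silyl enol ether of a 2-fluoro-4,6-dibenzyloxyphenyl benzyloxymethyl ketone. The feature exploited is that C4 sits on C4a, next to C8a of ring A: as a carbonyl it makes C3 an enolate carbon and activates the C8a–F bond, and it later becomes the interflavan carbon. One flask (asymmetric Mukaiyama aldol, then fluoride-triggered SNAr) builds ring C with cis C2/C3. Reduction, C4 ionisation with capture by C8 of benzylated (–)-epicatechin, and hydrogenolysis finish.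

Key step: step 4

Assumptions: compounds 1, 3, 7 and 11 are taken as commercial. The tartrate ligand of the step 4 catalyst is a known compound made from dibenzyl D-tartrate and 2,6-diisopropoxybenzoic acid. The C4 configuration of alcohol 10 is immaterial because C4 is ionised in step 7; 10 is drawn as the expected all-cis epimer.

Step 1
Reactants: 1 1,3,5-trifluorobenzene
Product: 2 1,3-bis(benzyloxy)-5-fluorobenzene
Conditions: BnOH (2.05 equiv), NaH, NMP, 0 → 100 °C
Reagents that add atoms: benzyl alcohol, OCc1ccccc1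
Why: Twofold nucleophilic aromatic substitution (SNAr) by sodium benzyloxide, in which each benzyloxy group that enters replaces an inductively activating fluorine, so the third displacement is much slower and the stoichiometry should hold the reaction at the monofluoride.

Step 2
Reactants: 2 1,3-bis(benzyloxy)-5-fluorobenzene; 3 2-(benzyloxy)-N-methoxy-N-methylacetamide
Product: 5 1-[2,4-bis(benzyloxy)-6-fluorophenyl]-2-(benzyloxy)ethan-1-one, via aryllithium 4 (not isolated)
Conditions: n-BuLi, THF, –78 °C; then 3, –78 °C; aq NH4Cl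
Reagents that add atoms: none
Why: Directed ortho-lithiation at the most acidic ring position, flanked by fluorine and a benzyloxy group, followed by Weinreb ketone synthesis, whose chelated tetrahedral intermediate prevents over-addition; at –78 °C the ortho-fluoroaryllithium should not lose LiF.

Step 3
Reactants: 5 1-[2,4-bis(benzyloxy)-6-fluorophenyl]-2-(benzyloxy)ethan-1-one
Product: 6 (Z)-2-(benzyloxy)-1-[2,4-bis(benzyloxy)-6-fluorophenyl]-1-(trimethylsilyloxy)ethene
Conditions: TMSOTf, Et3N, CH2Cl2, 0 °C; used crude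
Reagents that add atoms: trimethylsilyl trifluoromethanesulfonate, C[Si](C)(C)OS(=O)(=O)C(F)(F)F
Why: Soft enolisation and O-silylation (silyl enol ether formation) should give mainly the Z isomer, in which the twisted 2,6-disubstituted aryl group avoids the benzyloxy group; the geometry does not matter for the syn selectivity of step 4.

Step 4
Reactants: 6 (Z)-2-(benzyloxy)-1-[2,4-bis(benzyloxy)-6-fluorophenyl]-1-(trimethylsilyloxy)ethene; 7 4-(benzyloxy)benzaldehyde (1.2 equiv)
Product: 9 (2R,3S)-3,5,7-tris(benzyloxy)-2-[4-(benzyloxy)phenyl]-2,3-dihydro-4H-chromen-4-one, via syn-aldol trimethylsilyl ether 8 (not isolated)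
Conditions: chiral acyloxyborane catalyst made in situ from (2S,3S)-2-O-(2,6-diisopropoxybenzoyl)tartaric acid and BH3·THF (20 mol%), EtCN, –78 °C, until 6 is consumed; then Bu4NF (0.5 equiv), THF, –78 → 0 °C, same flask; pH 7 buffer
Reagents that add atoms: none
Why: The acyloxyborane binds aldehyde 7 and the enol silane attacks its carbonyl carbon through an open transition state to form C2–C3 (Mukaiyama aldol, giving silyl ether 8); fluoride then cleaves the O–Si bond and the alkoxide O1 adds to C8a, ipso to fluorine, giving a Meisenheimer anion delocalised onto the C4 carbonyl that expels fluoride (SNAr), so the fluoride is regenerated for the next molecule. The closest known reaction types are the acyloxyborane-catalysed syn-selective aldol of aryl ketone enol silanes with aromatic aldehydes and the alkoxide SNAr closure of the pyran ring of flavan-3-ols onto dialkoxyfluoroarenes; together they are the arene counterpart of the Danishefsky diene–aldehyde cyclocondensation, with C8a–F as the vinylogous leaving group. Ring C is closed by six-membered addition–elimination at C8a, 6-endo-trig with respect to the C4a=C8a bond of the vinylogous acyl fluoride that carries the charge to the C4 carbonyl (6-exo-trig if counted against C8a=C8), both allowed modes. C2 is set by the catalyst, which must deliver the enol silane to the si face of the aldehyde (the catalyst from unnatural (2S,3S)-tartaric acid is chosen because its mirror image is reported to direct attack to the re face of aromatic aldehydes, and the antipode would be taken should this substrate invert the sense), while C3 follows from the syn preference of the open transition state for either enol silane geometry; both centres pass unchanged into the ring, syn becoming 2,3-cis. The step needs ring closure to outrun retro-aldol cleavage of the aldolate and enolisation at C3 of 9: the ortho acyl group activates C8a, the two benzyloxy groups are meta to C8a and do not oppose the addition, fluoride is the best SNAr leaving group, the closure is six-membered, and 6 is consumed before fluoride is added so that no uncatalysed aldol competes. Only O1 can reach C8a, because the C3 oxygen is benzylated and a benzyloxy group is a far poorer leaving group than fluoride.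

Step 5
Reactants: 9 (2R,3S)-3,5,7-tris(benzyloxy)-2-[4-(benzyloxy)phenyl]-2,3-dihydro-4H-chromen-4-one
Product: 10 (2R,3R,4R)-3,5,7-tris(benzyloxy)-2-[4-(benzyloxy)phenyl]-3,4-dihydro-2H-chromen-4-ol
Conditions: NaBH4, CeCl3·7H2O, MeOH/THF, –40 → 0 °C
Reagents that add atoms: none
Why: Luche-type hydride reduction of the aryl ketone is fast at low temperature under nearly neutral conditions, so the base-sensitive C3 centre should not epimerise; hydride should enter anti to the pseudo-axial 3-benzyloxy group to give the all-cis alcohol, but either C4 epimer serves in step 7.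

Step 6
Reactants: 11 (–)-epicatechin
Product: 12 5,7,3',4'-tetra-O-benzyl-(–)-epicatechin
Conditions: BnBr (4.4 equiv), K2CO3, DMF, 0 °C → rt
Reagents that add atoms: benzyl bromide, BrCc1ccccc1
Why: Williamson ether synthesis in which only the four acidic phenols are deprotonated by K2CO3 and alkylated, the secondary 3-OH and both stereocentres remaining untouched.

Step 7
Reactants: 10 (2R,3R,4R)-3,5,7-tris(benzyloxy)-2-[4-(benzyloxy)phenyl]-3,4-dihydro-2H-chromen-4-ol; 12 5,7,3',4'-tetra-O-benzyl-(–)-epicatechin (3 equiv)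
Product: 13 3,5,7,4'-tetra-O-benzyl-(–)-epiafzelechin-(4β→8)-5,7,3',4'-tetra-O-benzyl-(–)-epicatechin
Conditions: TMSOTf (0.2 equiv), 4 Å MS, CH2Cl2, –78 → –30 °C; Et3N quench
Reagents that add atoms: none
Why: Acid-catalysed ionisation of the oxygen-stabilised benzylic C4–OH (lost as water, taken up by the sieves) to the flavan-4-yl cation and Friedel–Crafts capture by C8, the most nucleophilic position of 12 (the classical proanthocyanidin condensation); the arene should enter anti to the 3-benzyloxy and 2-aryl groups, both on the α face, so the new C4 centre is 4β (3,4-trans, 4R), and the excess of 12 suppresses self-condensation.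

Step 8
Reactants: 13 3,5,7,4'-tetra-O-benzyl-(–)-epiafzelechin-(4β→8)-5,7,3',4'-tetra-O-benzyl-(–)-epicatechin
Product: 14 (–)-epiafzelechin-(4β→8)-(–)-epicatechin
Conditions: H2 (1 atm), Pd(OH)2/C, THF/MeOH/H2O, rt
Reagents that add atoms: none
Why: Catalytic hydrogenolysis of the seven aryl benzyl ethers and the one alkyl benzyl ether under neutral conditions touches no stereocentre and should leave the interflavan C4–C8 bond and the pyran C–O bonds intact.

Compound list

1 | 1,3,5-trifluorobenzene | Fc1cc(F)cc(F)c1 | starting material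
2 | 1,3-bis(benzyloxy)-5-fluorobenzene | Fc1cc(OCc2ccccc2)cc(OCc2ccccc2)c1 | intermediate
3 | 2-(benzyloxy)-N-methoxy-N-methylacetamide | CON(C)C(=O)COCc1ccccc1 | starting material
4 | [2,4-bis(benzyloxy)-6-fluorophenyl]lithium | [Li]c1c(F)cc(OCc2ccccc2)cc1OCc1ccccc1 | intermediate
5 | 1-[2,4-bis(benzyloxy)-6-fluorophenyl]-2-(benzyloxy)ethan-1-one | O=C(COCc1ccccc1)c1c(F)cc(OCc2ccccc2)cc1OCc1ccccc1 | intermediate
6 | (Z)-2-(benzyloxy)-1-[2,4-bis(benzyloxy)-6-fluorophenyl]-1-(trimethylsilyloxy)ethene | C[Si](C)(C)O/C(=C\OCc1ccccc1)c1c(F)cc(OCc2ccccc2)cc1OCc1ccccc1 | intermediate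
7 | 4-(benzyloxy)benzaldehyde | O=Cc1ccc(OCc2ccccc2)cc1 | starting material
8 | (2S,3R)-2-(benzyloxy)-1-[2,4-bis(benzyloxy)-6-fluorophenyl]-3-[4-(benzyloxy)phenyl]-3-(trimethylsilyloxy)propan-1-one (syn aldol silyl ether) | C[Si](C)(C)O[C@H](c1ccc(OCc2ccccc2)cc1)[C@H](OCc1ccccc1)C(=O)c1c(F)cc(OCc2ccccc2)cc1OCc1ccccc1 | intermediate
9 | (2R,3S)-3,5,7-tris(benzyloxy)-2-[4-(benzyloxy)phenyl]-2,3-dihydro-4H-chromen-4-one (2,3-cis) | c1ccccc1COc1ccc([C@H]2Oc3cc(OCc4ccccc4)cc(OCc4ccccc4)c3C(=O)[C@H]2OCc2ccccc2)cc1 | intermediate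
10 | (2R,3R,4R)-3,5,7-tris(benzyloxy)-2-[4-(benzyloxy)phenyl]-3,4-dihydro-2H-chromen-4-ol (all-cis) | c1ccccc1COc1ccc([C@H]2Oc3cc(OCc4ccccc4)cc(OCc4ccccc4)c3[C@@H](O)[C@H]2OCc2ccccc2)cc1 | intermediate
11 | (–)-epicatechin, (2R,3R)-2-(3,4-dihydroxyphenyl)-3,4-dihydro-2H-chromene-3,5,7-triol | O[C@@H]1Cc2c(O)cc(O)cc2O[C@@H]1c1ccc(O)c(O)c1 | starting material
12 | 5,7,3',4'-tetra-O-benzyl-(–)-epicatechin, (2R,3R)-5,7-bis(benzyloxy)-2-[3,4-bis(benzyloxy)phenyl]-3,4-dihydro-2H-chromen-3-ol | O[C@@H]1Cc2c(OCc3ccccc3)cc(OCc3ccccc3)cc2O[C@@H]1c1ccc(OCc2ccccc2)c(OCc2ccccc2)c1 | intermediate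
13 | 3,5,7,4'-tetra-O-benzyl-(–)-epiafzelechin-(4β→8)-5,7,3',4'-tetra-O-benzyl-(–)-epicatechin (upper unit 2R,3R,4R; lower unit 2R,3R; lower 3-OH free) | c1ccccc1COc1ccc([C@H]2Oc3cc(OCc4ccccc4)cc(OCc4ccccc4)c3[C@H](c3c(OCc4ccccc4)cc(OCc4ccccc4)c4c3O[C@H](c3ccc(OCc5ccccc5)c(OCc5ccccc5)c3)[C@H](O)C4)[C@H]2OCc2ccccc2)cc1 | intermediate
14 | (–)-epiafzelechin-(4β→8)-(–)-epicatechin (upper unit 2R,3R,4R; lower unit 2R,3R) | Oc1ccc([C@H]2Oc3cc(O)cc(O)c3[C@H](c3c(O)cc(O)c4c3O[C@H](c3ccc(O)c(O)c3)[C@H](O)C4)[C@H]2O)cc1 | target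

Total step count: 8. Longest linear sequence: 7 steps (steps 1, 2, 3, 4, 5, 7, 8); step 6 prepares the lower unit in parallel.

Steps most likely to fail

Step 4. What may go wrong: insufficient facial or syn selectivity in the boron-catalysed addition to the α-benzyloxy enol silane, or erosion of both by retro-aldol cleavage of the fluoride-liberated aldolate and by enolisation at C3 before or after ring closure. The fallback uses auxiliary control and removes the carbonyl before the aryl ether bond is closed; it sets out from aldehyde 7 and aryllithium 4 and comes back at 10. Boron-mediated Evans syn-glycolate aldol of 7 with commercial (S)-4-benzyl-3-(benzyloxyacetyl)oxazolidin-2-one (Bu2BOTf, Et3N, CH2Cl2, –78 → 0 °C) should give (S)-4-benzyl-3-[(2S,3R)-2-(benzyloxy)-3-[4-(benzyloxy)phenyl]-3-hydroxypropanoyl]oxazolidin-2-one F1. Transamidation (MeNHOMe·HCl, AlMe3, CH2Cl2, 0 °C) gives the Weinreb amide (2S,3R)-2-(benzyloxy)-3-[4-(benzyloxy)phenyl]-3-hydroxy-N-methoxy-N-methylpropanamide F2. Addition of 4 (2.3 equiv, THF, –78 °C, cold AcOH quench) gives the β-hydroxy ketone (2S,3R)-2-(benzyloxy)-1-[2,4-bis(benzyloxy)-6-fluorophenyl]-3-[4-(benzyloxy)phenyl]-3-hydroxypropan-1-one F3. Hydroxyl-directed Evans–Saksena reduction (Me4NBH(OAc)3, MeCN/AcOH, –30 °C) gives the anti-1,3-diol (1R,2S,3R)-2-(benzyloxy)-1-[2,4-bis(benzyloxy)-6-fluorophenyl]-3-[4-(benzyloxy)phenyl]propane-1,3-diol F4, in which retro-aldol cleavage is no longer possible. KH, 18-crown-6, THF, 0 °C → rt then closes O1–C8a by alkoxide SNAr on the fluoroarene to give 10.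

Step 7. What may go wrong: self-condensation of the ionised upper unit through its own nucleophilic ring A, and further reaction of the dimer to oligomers. The fallback uses a blocking group; it sets out from 10 and comes back at 14. NBS (CH2Cl2, –78 → 0 °C) should brominate C8 of 10 to give (2R,3R,4R)-3,5,7-tris(benzyloxy)-2-[4-(benzyloxy)phenyl]-8-bromo-3,4-dihydro-2H-chromen-4-ol F5, whose ring A is blocked and deactivated. Condensation with 12 under the conditions of step 7 gives 8-bromo-3,5,7,4'-tetra-O-benzyl-epiafzelechin-(4β→8)-5,7,3',4'-tetra-O-benzyl-epicatechin F6. H2, Pd(OH)2/C, Et3N, THF/MeOH/H2O removes the bromine together with the eight benzyl groups to give 14.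

Step 2. What may go wrong: loss of LiF from the ortho-fluoroaryllithium to an aryne, or deprotonation between the two benzyloxy groups or at a benzylic CH2 followed by rearrangement. The fallback replaces deprotonation by halogen–magnesium exchange; it sets out from 2 and comes back at 5. NBS (MeCN, 0 °C) should brominate 2 ortho to fluorine and para to a benzyloxy group to give 1,5-bis(benzyloxy)-2-bromo-3-fluorobenzene F7. iPrMgCl·LiCl (THF, –20 °C) gives chloro[2,4-bis(benzyloxy)-6-fluorophenyl]magnesium F8, which should not eliminate fluoride at this temperature and is acylated by 3 to give 5.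

Further compounds

F1 | step 4 | (S)-4-benzyl-3-[(2S,3R)-2-(benzyloxy)-3-[4-(benzyloxy)phenyl]-3-hydroxypropanoyl]oxazolidin-2-one | O[C@H](c1ccc(OCc2ccccc2)cc1)[C@H](OCc1ccccc1)C(=O)N1C(=O)OC[C@@H]1Cc1ccccc1
F2 | step 4 | (2S,3R)-2-(benzyloxy)-3-[4-(benzyloxy)phenyl]-3-hydroxy-N-methoxy-N-methylpropanamide | O[C@H](c1ccc(OCc2ccccc2)cc1)[C@H](OCc1ccccc1)C(=O)N(C)OC
F3 | step 4 | (2S,3R)-2-(benzyloxy)-1-[2,4-bis(benzyloxy)-6-fluorophenyl]-3-[4-(benzyloxy)phenyl]-3-hydroxypropan-1-one | O[C@H](c1ccc(OCc2ccccc2)cc1)[C@H](OCc1ccccc1)C(=O)c1c(F)cc(OCc2ccccc2)cc1OCc1ccccc1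
F4 | step 4 | (1R,2S,3R)-2-(benzyloxy)-1-[2,4-bis(benzyloxy)-6-fluorophenyl]-3-[4-(benzyloxy)phenyl]propane-1,3-diol | O[C@H](c1ccc(OCc2ccccc2)cc1)[C@H](OCc1ccccc1)[C@H](O)c1c(F)cc(OCc2ccccc2)cc1OCc1ccccc1
F5 | step 7 | (2R,3R,4R)-3,5,7-tris(benzyloxy)-2-[4-(benzyloxy)phenyl]-8-bromo-3,4-dihydro-2H-chromen-4-ol | c1ccccc1COc1ccc([C@H]2Oc3c(Br)c(OCc4ccccc4)cc(OCc4ccccc4)c3[C@@H](O)[C@H]2OCc2ccccc2)cc1
F6 | step 7 | 8-bromo-3,5,7,4'-tetra-O-benzyl-epiafzelechin-(4β→8)-5,7,3',4'-tetra-O-benzyl-epicatechin | c1ccccc1COc1ccc([C@H]2Oc3c(Br)c(OCc4ccccc4)cc(OCc4ccccc4)c3[C@H](c3c(OCc4ccccc4)cc(OCc4ccccc4)c4c3O[C@H](c3ccc(OCc5ccccc5)c(OCc5ccccc5)c3)[C@H](O)C4)[C@H]2OCc2ccccc2)cc1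
F7 | step 2 | 1,5-bis(benzyloxy)-2-bromo-3-fluorobenzene | Brc1c(F)cc(OCc2ccccc2)cc1OCc1ccccc1
F8 | step 2 | chloro[2,4-bis(benzyloxy)-6-fluorophenyl]magnesium | Cl[Mg]c1c(F)cc(OCc2ccccc2)cc1OCc1ccccc1
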